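**No constants.** I had no rate constants for the three steps: starting material binding enzyme to give complex, complex releasing target, and protic impurity quenching starting material. So I began from what the elm flask, the very flask asked about, had shown so far.

- elm: starting material 0.050 M; protic impurity 1 mM; enzyme 5 µM; the very flask that is asked about, followed so far
- flask: starting material 0.050 M; protic impurity 1.00 mM; enzyme 5.0 µM; time 5.0 h

elm run (percent of the starting material charged): time / h: target / % = 0.333: 18.1; 1.00: 27.6; 2.00: 27.8; 3.00: 27.7; 4.00: 27.1

(each reading ± 0.5 percentage points)

- what is taken out of target is counted as made
- the numbers in the tables scatter with a standard deviation of 0.5 percentage points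
- steps thought possible: starting material + protic impurity -> quenched substrate; complex <-> enzyme + target; starting material + enzyme <-> complex
- additions bring no volume worth counting

- autumn: at 5.0 h add starting material, 50.0% of the amount charged, then wait 1.5 h
- winter: at 5.0 h take out 90% of the target then present, then wait 1.5 h
- dusk: change nothing and wait 1.5 h more
- noon: at 5.0 h add enzyme, 100% of the amount charged, then wait 1.5 h

- target, in percent of the starting material first charged, at 5.0 h
- the remedy with the largest gain of target, or "none" below 2 percentage points (autumn / winter / dusk / noon / none)
- target present, with what was taken out counted in, in percent of the starting material first charged, after autumn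
- target present, with what was taken out counted in, in percent of the starting material first charged, after noon

**Two ends.** From 1.00 h to 4.00 h the elm target stood between 27.1% and 27.8%, with a mean of 27.6%. I read that flat level as a balance, thermodynamic control in the usual term. The impurity can remove 2.00% of the charge. If that loss came before the flat readings, the target at 5.0 h stays at the mean, my upper bound. If it came after them, the target falls to 27.0%, my lower bound.

**The join.** Midway between those cases I took the plateau share, the target as a part of the material still able to become target: 27.8%. My own figure for 5.0 h was 27.3%. Autumn gave me 41.2%. Winter, with 24.5% taken out, gave 45.0%, more than autumn. Enzyme stands on both sides of the overall change, so for noon I kept the share and 27.3%.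

**The forecast.** It said “The flat level is therefore the reversible enzymatic equilibrium” and gave 27.3%, inside my bracket, with 41.3% after autumn, 27.3% after noon and winter as the best remedy.

**The result.** The flask gave 27.3%, inside the bracket, with 41.1% after autumn, 27.3% after noon and winter ahead by a gain of 18 percentage points.

    starting material + protic impurity → quenched substrate (k = 18.5 L mol⁻¹ min⁻¹)
    complex ⇌ enzyme + target (K = 0.0322 M, k = 423 min⁻¹)
    starting material + enzyme ⇌ complex (K = 12.0 L mol⁻¹, k = 1.27 × 10⁵ L mol⁻¹ min⁻¹)

The target in this flask stops near the plateau share of 27.8% that I read because of the back reaction of complex to starting material and enzyme: the run without that step reached 98.0% against 27.3%. A neighbour flask, charged with 0.12 M of starting material, has a pool of 99.2%. The same share makes that 27.6%, and the neighbour flask stood at 27.6%.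

The runs were generated by integration from invented constants, noise included.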